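The 7,9-dioxabicyclo[4.2.1]nonane cage is disconnected as a (4+3) adduct. Its C25–O–C17 bridge (acetal CH, ether oxygen, quaternary carbinol carbon of the dioxolane ring) is a masked carbonyl ylide, and the oxepane arc C13–C14–C15–C16, anchored on ring C, is a 1-oxygenated diene. In one operation a sclareol-derived tricyclic siloxydiene and an aspartate-derived 2-methoxy-4-siloxy-1,3-dioxole are joined through C13–C25 and C16–C17; this closes the oxepane and sets C13, C16, C17 and C25. Hydroxyl-directed hydrogenation (C14), lactone-to-lactol reduction, two acetylations and a final debenzylation complete the route.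

Key step: step 12

Remark on numbering: ring carbons C1–C14 follow podocarpane numbering (gem-dimethyl at C4, methyls on C10 and C8); C15 = CH2 on C14, C16 = CH–O, C17 = quaternary O-bearing carbon, C18/C19 = CH2CO2H, C24 = acetoxy acetal carbon, C25 = acetal CH on C13; α/β refer to the usual drawing with the C10 methyl β. The stereocentre of the aspartate-derived partner becomes sp2 in step 12, so its configuration is immaterial.

Step 1
Reactants: 1 (−)-sclareol
Product: 2 8α-hydroxy-14,15-dinorlabdan-13-one
Conditions: KMnO4, acetone–H2O, 0 °C to rt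
Reagents that add atoms: none
Why: Permanganate cleaves the vinyl group and the resulting α-hydroxy acid is oxidatively decarboxylated to the methyl ketone (oxidative degradation of a tertiary allylic alcohol), with no stereocentre touched.

Step 2
Reactants: 2 8α-hydroxy-14,15-dinorlabdan-13-one
Product: 3 methyl 5-[(1R,2R,4aS,8aS)-2-hydroxy-2,5,5,8a-tetramethyldecahydronaphthalen-1-yl]-3-oxopentanoate
Conditions: NaH, (MeO)2CO, THF, reflux; then AcOH
Reagents that add atoms: dimethyl carbonate, COC(=O)OC
Why: Claisen-type carboxylation of the methyl-side enolate of the methyl ketone with dimethyl carbonate should give the β-keto ester, the hindered tertiary alkoxide being a spectator.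

Step 3
Reactants: 3 methyl 5-[(1R,2R,4aS,8aS)-2-hydroxy-2,5,5,8a-tetramethyldecahydronaphthalen-1-yl]-3-oxopentanoate
Product: 4 methyl 8β-methyl-13-oxopodocarpane-14β-carboxylate
Conditions: SnCl4, CH2Cl2, −20 °C to rt
Reagents that add atoms: none
Why: SnCl4 ionises the tertiary C8 alcohol and the tin-bound β-keto ester enol captures the cation through a chair transition state (intramolecular SN1 C-alkylation, the last ring closure of a polyene-type cationic cyclisation), which places the new C8–C14 bond equatorial (α) and the C8 methyl axial (β) in a trans B/C fusion, the C14 ester settling equatorial.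

Step 4
Reactants: 4 methyl 8β-methyl-13-oxopodocarpane-14β-carboxylate
Product: 5 methyl 8β-methyl-13-(trifluoromethylsulfonyloxy)podocarp-13-ene-14-carboxylate
Conditions: Tf2O, i-Pr2NEt, CH2Cl2, −78 to 0 °C
Reagents that add atoms: trifluoromethanesulfonic anhydride, O=S(=O)(OS(=O)(=O)C(F)(F)F)C(F)(F)F
Why: O-sulfonylation of the enol of the β-keto ester (enol triflate formation) fixes the C13=C14 double bond.

Step 5
Reactants: 5 methyl 8β-methyl-13-(trifluoromethylsulfonyloxy)podocarp-13-ene-14-carboxylate
Product: 6 methyl 8β-methylpodocarp-13-ene-14-carboxylate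
Conditions: Pd(OAc)2 (cat.), PPh3, HCO2H, n-Bu3N, DMF, 60 °C
Reagents that add atoms: none
Why: Palladium-catalysed formate reduction of the enol triflate (oxidative addition, decarboxylation of formate to a palladium hydride, reductive elimination) replaces the triflate by hydrogen and leaves the conjugated ester.

Step 6
Reactants: 6 methyl 8β-methylpodocarp-13-ene-14-carboxylate
Product: 7 (8β-methylpodocarp-13-en-14-yl)methanol
Conditions: i-Bu2AlH, CH2Cl2, −78 to 0 °C; aqueous KNaC4H4O6
Reagents that add atoms: none
Why: 1,2-Reduction of the enoate by the aluminium hydride gives the allylic alcohol.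

Step 7
Reactants: 7 (8β-methylpodocarp-13-en-14-yl)methanol
Product: 8 8β-methylpodocarp-13-ene-14-carbaldehyde
Conditions: MnO2, CH2Cl2, rt
Reagents that add atoms: none
Why: Allylic oxidation on MnO2 stops at the enal.

Step 8
Reactants: 8 8β-methylpodocarp-13-ene-14-carbaldehyde
Product: 10 (2E)-2-(8β-methylpodocarpan-14-ylidene)acetaldehyde, via methoxydiene 9 (not isolated)
Conditions: Ph3P(CH2OMe)Cl, KN(SiMe3)2, THF, 0 °C to rt; then 2 M HCl, THF, rt
Reagents that add atoms: (methoxymethyl)triphenylphosphonium chloride, COC[P+](c1ccccc1)(c1ccccc1)c1ccccc1.[Cl-]; water, O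
Why: Wittig olefination with the methoxymethylene ylide gives the dienol methyl ether, whose hydrolysis by γ-protonation at C13 should deliver the one-carbon-homologated conjugated enal with the aldehyde turned away from quaternary C8.

Step 9
Reactants: 10 (2E)-2-(8β-methylpodocarpan-14-ylidene)acetaldehyde
Product: 11 8β-methyl-14-[(E)-2-(trimethylsilyloxy)ethenyl]podocarp-13-ene
Conditions: Me3SiOTf, Et3N, Et2O, 0 °C; used crude
Reagents that add atoms: trimethylsilyl trifluoromethanesulfonate, C[Si](C)(C)OS(=O)(=O)C(F)(F)F
Why: Soft enolisation removes the only γ-hydrogen available (C13–H, C8 being quaternary) and O-silylates the s-trans enal, which should give the 1E siloxydiene.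

Step 10
Reactants: 12 L-aspartic acid 4-benzyl ester
Product: 13 (2S)-4-benzyloxy-2-hydroxy-4-oxobutanoic acid
Conditions: NaNO2, 1 M H2SO4, 0 °C to rt
Reagents that add atoms: water, O
Why: Diazotisation of the α-amino acid, in which the carboxylate displaces N2 to an α-lactone that water opens, gives the α-hydroxy acid with net retention.

Step 11
Reactants: 13 (2S)-4-benzyloxy-2-hydroxy-4-oxobutanoic acid
Product: 14 benzyl 2-[(4S)-2-methoxy-5-oxo-1,3-dioxolan-4-yl]acetate
Conditions: HC(OMe)3, pyridinium p-toluenesulfonate (cat.), toluene, 50 °C, MeOH removed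
Reagents that add atoms: trimethyl orthoformate, COC(OC)OC
Why: Acid-catalysed orthoester exchange closes the α-hydroxy acid onto the orthoformate carbon as a five-membered 2-methoxy-1,3-dioxolan-4-one (cyclic mixed orthoester formation), as a mixture of C2 epimers.

Step 12
Reactants: 11 8β-methyl-14-[(E)-2-(trimethylsilyloxy)ethenyl]podocarp-13-ene; 14 benzyl 2-[(4S)-2-methoxy-5-oxo-1,3-dioxolan-4-yl]acetate
Product: 17 benzyl ester of the Δ14(15) 16-hydroxy-24-oxo cage acid, via silyl ketene acetal 15 (not isolated), via silyl ether 16 (not isolated)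
Conditions: 14, LiN(SiMe3)2 (1.05 equiv), Me3SiCl, THF, −78 °C; the solution of 15 added slowly to 11, Me3SiOTf (0.2 equiv), 2,6-di-tert-butylpyridine (cat.), CH2Cl2, −78 to −40 °C; then 1 M HCl, THF, 0 °C
Reagents that add atoms: none
Why: Proposed new method: Me3SiOTf ionises the C25–OMe orthoester of 15 to a 4-siloxy-1,3-dioxolium ion (the O-silylated form of a mesoionic carbonyl ylide), the γ-carbon C13 of the s-cis dienol ether 11 adds to C25 (vinylogous Mukaiyama addition) and the O-silyl oxocarbenium ion so formed at C16 is captured by the ketene-acetal carbon C17 (intramolecular Mukaiyama aldol), silyl transfer returning Me3SiOTf, so that the net result is a stepwise cationic (4+3) annulation. The closest known reaction types are Lewis-acid (4+3) cycloadditions of siloxyallyl cations with dienes and Me3SiOTf-mediated annulations of bis-silyl nucleophiles with dielectrophiles; each half (siloxydiene plus orthoester, Mukaiyama aldol) is known on its own, but their union on a dioxolium ion is not. Only the oxepane ring is closed, by a 7-(enolexo)-exo-trig aldol attack of C17 on C16 that can only bridge the existing five-membered ring cis, which gives the 7,9-dioxabicyclo[4.2.1]nonene. C13 is set by attack anti to the axial 8β-methyl (α face); C25, and with it C17, by the orientation in which the diene edge C14–C15, whose C14 carries quaternary C8, lies over the unsubstituted ring oxygen and away from the C24 siloxy edge; C16 by the E enol ether, which keeps oxygen on the outside of the diene and so cis to C12. The step needs γ- over α-attack of the dienol ether (C15 is shielded by the C8-bearing C14), closure at C16 and not at tetrasubstituted C14 (the (3+2) mode), an s-cis diene (favoured by C8, as in 2-tert-alkylbutadienes) and suppression of self-condensation of 15 (slow addition to 11 and catalyst). Precursor 15 is made in the flask by enolising only the lactone C17–H of 14 with in situ O-silylation, since LiN(SiMe3)2 should deprotonate the dioxolanone faster than the less acidic side-chain ester, whose enolate would eliminate the ring oxygen.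

Step 13
Reactants: 17 benzyl ester of the Δ14(15) 16-hydroxy-24-oxo cage acid
Product: 18 benzyl ester of the 14α-H 16-hydroxy-24-oxo cage acid
Conditions: H2 (1 atm), [Ir(cod)(PCy3)(py)]PF6 (cat.), CH2Cl2, rt
Reagents that add atoms: none
Why: Hydroxyl-directed homogeneous hydrogenation: the cationic iridium catalyst binds the C16 hydroxyl and should deliver H2 to the C14=C15 face syn to it, which is also the face anti to the axial 8β-methyl, so C14 receives its α-hydrogen and ring C is trans-fused to the oxepane.

Step 14
Reactants: 18 benzyl ester of the 14α-H 16-hydroxy-24-oxo cage acid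
Product: 19 benzyl ester of the 16-acetoxy-24-oxo cage acid
Conditions: Ac2O, pyridine, DMAP (cat.), CH2Cl2, rt
Reagents that add atoms: acetic anhydride, CC(=O)OC(C)=O
Why: DMAP-catalysed acylation of the secondary C16 alcohol, done before the lactone is reduced so that this hydroxyl cannot later take part in acetal exchange.

Step 15
Reactants: 19 benzyl ester of the 16-acetoxy-24-oxo cage acid
Product: 20 benzyl ester of the 16-acetoxy-24-hydroxy cage acid (lactol)
Conditions: disiamylborane, THF, 0 °C to rt; then H2O
Reagents that add atoms: none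
Why: Disiamylborane reduces lactones to lactols but not carboxylic esters (chemoselective borane reduction of a lactone carbonyl), so the activated dioxolanone carbonyl should be taken to the hemiacetal while the acetate and the benzyl ester survive, the borinate holding the lactol closed until work-up.

Step 16
Reactants: 20 benzyl ester of the 16-acetoxy-24-hydroxy cage acid (lactol)
Product: 21 benzyl ester of the target
Conditions: Ac2O, pyridine, DMAP (cat.), CH2Cl2, 0 °C
Reagents that add atoms: acetic anhydride, CC(=O)OC(C)=O
Why: Acylation of the equilibrating lactol should favour the anomer whose hydroxyl lies on the exo face, anti to the four-carbon bridge C13–C16 (kinetic anomeric acylation), which is the C24 configuration of the target.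

Step 17
Reactants: 21 benzyl ester of the target
Product: 22 target acid CNP0138244.2
Conditions: H2 (1 atm), Pd/C, EtOAc, rt
Reagents that add atoms: none
Why: Neutral hydrogenolysis of the benzyl ester frees the acid without activating the neighbouring acetoxy acetal, which an acidic or basic deprotection would endanger.

Compound list
1 | (−)-sclareol, (13R)-labd-14-ene-8α,13-diol | C=C[C@](C)(O)CC[C@@H]1[C@@]2(C)CCCC(C)(C)[C@@H]2CC[C@@]1(C)O | starting material
2 | 8α-hydroxy-14,15-dinorlabdan-13-one | CC(=O)CC[C@@H]1[C@@]2(C)CCCC(C)(C)[C@@H]2CC[C@@]1(C)O | intermediate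
3 | methyl 5-[(1R,2R,4aS,8aS)-2-hydroxy-2,5,5,8a-tetramethyldecahydronaphthalen-1-yl]-3-oxopentanoate | COC(=O)CC(=O)CC[C@@H]1[C@@]2(C)CCCC(C)(C)[C@@H]2CC[C@@]1(C)O | intermediate
4 | methyl 8β-methyl-13-oxopodocarpane-14β-carboxylate (5α-H, 9α-H, 14α-H) | COC(=O)[C@@H]1C(=O)CC[C@H]2[C@@]1(C)CC[C@H]1C(C)(C)CCC[C@]21C | intermediate
5 | methyl 8β-methyl-13-(trifluoromethylsulfonyloxy)podocarp-13-ene-14-carboxylate | COC(=O)C1=C(OS(=O)(=O)C(F)(F)F)CC[C@H]2[C@@]1(C)CC[C@H]1C(C)(C)CCC[C@]21C | intermediate
6 | methyl 8β-methylpodocarp-13-ene-14-carboxylate | COC(=O)C1=CCC[C@H]2[C@@]1(C)CC[C@H]1C(C)(C)CCC[C@]21C | intermediate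
7 | (8β-methylpodocarp-13-en-14-yl)methanol | OCC1=CCC[C@H]2[C@@]1(C)CC[C@H]1C(C)(C)CCC[C@]21C | intermediate
8 | 8β-methylpodocarp-13-ene-14-carbaldehyde | O=CC1=CCC[C@H]2[C@@]1(C)CC[C@H]1C(C)(C)CCC[C@]21C | intermediate
9 | 14-(2-methoxyethenyl)-8β-methylpodocarp-13-ene (E/Z mixture) | COC=CC1=CCC[C@H]2[C@@]1(C)CC[C@H]1C(C)(C)CCC[C@]21C | intermediate
10 | (2E)-2-(8β-methylpodocarpan-14-ylidene)acetaldehyde (CHO cis to C13) | O=C/C=C1\CCC[C@H]2[C@@]1(C)CC[C@H]1C(C)(C)CCC[C@]21C | intermediate
11 | 8β-methyl-14-[(E)-2-(trimethylsilyloxy)ethenyl]podocarp-13-ene | C[Si](C)(C)O/C=C/C1=CCC[C@H]2[C@@]1(C)CC[C@H]1C(C)(C)CCC[C@]21C | intermediate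
12 | L-aspartic acid 4-benzyl ester | N[C@@H](CC(=O)OCc1ccccc1)C(=O)O | starting material
13 | (2S)-4-benzyloxy-2-hydroxy-4-oxobutanoic acid | O[C@@H](CC(=O)OCc1ccccc1)C(=O)O | intermediate
14 | benzyl 2-[(4S)-2-methoxy-5-oxo-1,3-dioxolan-4-yl]acetate (both C2 epimers) | COC1O[C@@H](CC(=O)OCc2ccccc2)C(=O)O1 | intermediate
15 | benzyl 2-[2-methoxy-5-(trimethylsilyloxy)-1,3-dioxol-4-yl]acetate | COC1OC(CC(=O)OCc2ccccc2)=C(O[Si](C)(C)C)O1 | intermediate
16 | 16-O-trimethylsilyl ether of 17 | O=C1O[C@H]2O[C@]1(CC(=O)OCc3ccccc3)[C@H](O[Si](C)(C)C)C=C1[C@@H]2CC[C@H]2[C@@]1(C)CC[C@H]1C(C)(C)CCC[C@]21C | intermediate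
17 | benzyl ester of the Δ14(15) 16-hydroxy-24-oxo cage acid: ring-C-fused 7,9-dioxabicyclo[4.2.1]non-3-en-8-one with CH2CO2Bn on C17; 13β-H; 16-OH cis to C12 and on the side of the ether bridge | O=C1O[C@H]2O[C@]1(CC(=O)OCc3ccccc3)[C@H](O)C=C1[C@@H]2CC[C@H]2[C@@]1(C)CC[C@H]1C(C)(C)CCC[C@]21C | intermediate
18 | 14α-H dihydro derivative of 17 (13β-H, 14α-H) | O=C1O[C@H]2O[C@]1(CC(=O)OCc3ccccc3)[C@H](O)C[C@@H]1[C@@H]2CC[C@H]2[C@@]1(C)CC[C@H]1C(C)(C)CCC[C@]21C | intermediate
19 | 16-acetate of 18 | O=C1O[C@H]2O[C@]1(CC(=O)OCc3ccccc3)[C@H](OC(C)=O)C[C@@H]1[C@@H]2CC[C@H]2[C@@]1(C)CC[C@H]1C(C)(C)CCC[C@]21C | intermediate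
20 | 24-lactol of 19 (both C24 anomers) | OC1O[C@H]2O[C@]1(CC(=O)OCc3ccccc3)[C@H](OC(C)=O)C[C@@H]1[C@@H]2CC[C@H]2[C@@]1(C)CC[C@H]1C(C)(C)CCC[C@]21C | intermediate
21 | benzyl ester of the target (16,24-diacetate, 24-OAc exo) | CC(=O)O[C@H]1O[C@H]2O[C@]1(CC(=O)OCc3ccccc3)[C@H](OC(C)=O)C[C@@H]1[C@@H]2CC[C@H]2[C@@]1(C)CC[C@H]1C(C)(C)CCC[C@]21C | intermediate
22 | CNP0138244.2 | CC(=O)O[C@H]1O[C@H]2O[C@]1(CC(=O)O)[C@H](OC(C)=O)C[C@@H]1[C@@H]2CC[C@H]2[C@@]1(C)CC[C@H]1C(C)(C)CCC[C@]21C | target

Total step count: 17. Longest linear sequence: 15 steps (steps 1–9 and 12–17); steps 10–11 prepare the second fragment.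

Steps most likely to fail

Step 12 (proposed new method). The dienol ether may be attacked at C15 instead of C13, the second bond may close at C14 in the (3+2) sense, the ambiphilic dioxole 15 may condense with itself, the side-chain ester of 14 may be enolised and eliminate, or face selection at C25 may be poor. The fallback uses known chemistry only. It sets out from 11 and from 13 and comes back at 17. Siloxydiene 11 undergoes the known γ-selective vinylogous Mukaiyama addition to trimethyl orthoformate (ZnCl2 cat., CH2Cl2) to give (2E)-2-[13α-(dimethoxymethyl)-8β-methylpodocarpan-14-ylidene]acetaldehyde F1. Hydroxy acid 13 is condensed with pivalaldehyde (acid catalysis, water removed) to the cis dioxolanone benzyl 2-[(2S,4S)-2-tert-butyl-5-oxo-1,3-dioxolan-4-yl]acetate F2. Its lithium enolate (LiN(SiMe3)2, THF, −78 °C) adds to the aldehyde of F1 anti to the tert-butyl group (self-regeneration of the C17 stereocentre) to give the aldol adduct F3. Camphorsulfonic acid in warm toluene then exchanges the pivalaldehyde acetal for the internal C25 dimethyl acetal, pivalaldehyde dimethyl acetal being distilled off, and closes the cage to 17. The weak points of this detour would be facial selectivity at C16 in the aldol step and competing acetal closure through the C16 hydroxyl.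

Step 16. The lactol may be acylated as the wrong anomer if ring opening and reclosure are slow, since hydride enters the dioxolanone from the exo face and first leaves the hydroxyl endo. The fallback sets out from 20 and comes back at 21: a Mitsunobu esterification of the unequilibrated endo lactol with acetic acid (PPh3, diisopropyl azodicarboxylate, THF, 0 °C) installs the acetate with inversion at C24, on the exo face, instead of relying on equilibration.

Step 3. The tertiary alcohol may close on the ketone oxygen to a cyclic enol ether instead of alkylating carbon, or ionise sluggishly. The fallback sets out from 3 and comes back at 4: dehydration (SOCl2, pyridine, −20 °C) gives the exocyclic alkene methyl 5-[(1S,4aS,8aS)-5,5,8a-trimethyl-2-methylidenedecahydronaphthalen-1-yl]-3-oxopentanoate F4 (with ring-alkene isomers), and proton-initiated cyclisation of the alkene (CF3CO2H, CH2Cl2, 0 °C) generates the same C8 cation without an oxygen nucleophile at C8, giving 4.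

Further compounds
F1 | step 12 | (2E)-2-[13α-(dimethoxymethyl)-8β-methylpodocarpan-14-ylidene]acetaldehyde | O=C/C=C1\[C@@H](C(OC)OC)CC[C@H]2[C@@]1(C)CC[C@H]1C(C)(C)CCC[C@]21C
F2 | step 12 | benzyl 2-[(2S,4S)-2-tert-butyl-5-oxo-1,3-dioxolan-4-yl]acetate | CC(C)(C)[C@H]1O[C@@H](CC(=O)OCc2ccccc2)C(=O)O1
F3 | step 12 | aldol adduct of F2 (at C17, anti to tert-butyl) with the aldehyde of F1 (16-hydroxy, C14=C15 retained) | CC(C)(C)[C@H]1O[C@](CC(=O)OCc4ccccc4)([C@H](O)/C=C2\[C@@H](C(OC)OC)CC[C@H]3[C@@]2(C)CC[C@H]2C(C)(C)CCC[C@]32C)C(=O)O1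
F0 | step 16 | none | none
F4 | step 3 | methyl 5-[(1S,4aS,8aS)-5,5,8a-trimethyl-2-methylidenedecahydronaphthalen-1-yl]-3-oxopentanoate | COC(=O)CC(=O)CC[C@H]1C(=C)CC[C@H]2C(C)(C)CCC[C@]12C
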